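## The problem

The target 30 joins a hydroquinone monomethyl ether, through an (E)-trisubstituted alkene and a β,γ-unsaturated ketone, to a cyclopentane with two adjacent quaternary ring carbons. C-a carries a methyl group and the CH2–C(=O) arm; C-b carries a methyl group and the acyl carbon of an (E)-γ-hydroxy enone. These two carbons are the only stereocentres. Both are R, the methyl groups are cis, and so the two carbon arms are cis as well. No other stereocentre can relay configuration to them, so their relative configuration has to come from a ring and their absolute configuration from a reagent or catalyst. They in turn control nothing, since both alkenes are matters of geometry only.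

The chain is best assembled convergently from an arene half carrying the (E)-2-methylbut-2-enyl unit and a cyclopentane half carrying the enone. The late intermediates are fragile. The β,γ-unsaturated ketone moves into conjugation under base or acid, and its doubly activated CH2 can add to the enone carbonyl through a six-membered ring. The enone is a Michael acceptor and is reducible. The free 4-alkoxyphenol is easily oxidised.

The feature that opens the problem is that the first arm carbons, the CH2 on C-a and the acyl carbon on C-b, sit cis on neighbouring ring carbons. Joining them gives a cyclobutene fused to the cyclopentane, the meso hydrocarbon cis-1,5-dimethylbicyclo[3.2.0]hept-6-ene 5. Each alkene carbon of 5 lacks only the next carbon of its arm, so a ring-opening cross-metathesis that tells the two enantiotopic alkene carbons apart fixes both quaternary centres and delivers two different arm ends in one step.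

## Retrosynthesis

**30 to 29.** The last step only removes two silyl ethers, the aryl triisopropylsilyl ether and the tertiary triethylsilyl ether. Both fall to buffered fluoride, so nothing basic or acidic meets the β,γ-unsaturated ketone once it exists.

**29 to 16 and 26.** The bond between the arm carbonyl carbon and the allylic CH2 is cut. This divides the molecule into two halves of similar size and keeps the trisubstituted alkene preformed in the arene half. Cutting at the alkene or at the ArCH2–CH bond would instead require a late olefination next to a sensitive ketone. In the forward sense, the α-sulfonyl carbanion of allylic sulfone 26 adds through its α-carbon to aldehyde 16 to give 27, oxidation gives β-keto sulfone 28, and reductive desulfonylation gives 29. The forward steps must accept an enone in the aldehyde partner and must leave the alkene E and out of conjugation.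

**16 to 9 and 12.** The enone Cα=Cβ bond is cut: acetal hydrolysis (15 to 16), elimination (13 via 14 to 15) and a crossed aldol addition of methyl ketone 9 to aldehyde 12. The enone is made before the arm ketone because 9 has a single enolisable position and 12 has none, so the aldol is unambiguous. With the arm ketone present this would not hold. Aldehyde 12 comes in two steps from hydroxy ester 10 via 11.

**9 to 7.** Ketone 9 is the Wacker product of vinyl acetal 8, and 8 is the methanol adduct of enol ether 7. No carbon–carbon bond is involved. The acetal keeps the aldehyde arm silent while the acetyl group is made and condensed.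

**7 to 5 and 6.** Two carbon–carbon double bonds are formed while the cyclobutene of 5 is opened by butyl vinyl ether 6. An enol ether is preferred to ethene, which would give a meso divinyl compound, and to a styrene, whose aryl group would have to be cleaved off again. It puts a masked acetaldehyde on C-a and a masked acetyl on C-b, with the right carbon count and unlike reactivity. The precursor is a C9 hydrocarbon with a mirror plane and no stereochemical problem of its own. The forward reaction has to choose one enantiotopic alkene carbon at an alkene flanked by two quaternary carbons.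

**5 to 1 and 2.** The cyclobutene is traced to diacid 4, its anhydride 3, and a [2+2] photocycloaddition of 1,2-dimethylcyclopentene 1 with maleic anhydride 2. The two carboxyl carbons are sacrificed, and the cis ring fusion that later becomes the cis relation of the arms is enforced by the bicyclo[3.2.0] skeleton.

**26 to 17 and 22.** Sulfone 26 comes from bromide 25 and alcohol 24, the reduction product of enal 23. Enal 23 is the cross-metathesis product of allylarene 21 with methacrolein 22, which sets the E geometry thermodynamically. Arene 21 is the methyl ether of phenol 20, and 20 is the Claisen product of allyl ether 19. The rearrangement puts the allyl group on the only free ortho position of the oxygen that later carries the methyl group, so the substitution pattern is not left to electrophilic substitution. Ether 19 comes from monosilyl ether 18 and this from 2-methylhydroquinone 17, whose less hindered hydroxyl is silylated first.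

## Roads not taken

**Alternative 1:** All four ring bonds at C-a and C-b other than the bond between them are cut. Butane-2,3-dione A1 brings both quaternary carbons with their methyl groups. Two molecules of dimethyl 3-oxopentanedioate A2 condense on it in buffered water (Weiss–Cook reaction, aldol and Michael steps) to the cis-fused diquinane tetraester A3. Hydrolysis and decarboxylation would give dione A4. Removal of one carbonyl group would give the meso ketone A5. An enantiopure lithium amide with Me3SiCl would give silyl enol ether A6 by choice between enantiotopic α-protons, and ozonolysis would give formyl acid A7.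

- Merits: cheap reagents, water as solvent, no photochemistry, no lead, and a cis-dimethyl pattern that cannot go wrong. A7 has the acyl carbon on C-b and the two-carbon arm on C-a at different oxidation levels.
- Weak points: four ester carbons and one ketone oxygen are built only to be removed. Taking A4 to A5 needs a statistical mono-protection. The chiral base is stoichiometric. The formyl group of A7 still lacks the second enone carbon that the vinyl group of 7 already has.
- Comparison: in robustness and scale of the ring-forming steps this road is better than the photocycloaddition and lead tetraacetate sequence. The chosen plan sets against it catalytic enantiocontrol, a route without deoxygenation, and both arm ends delivered at the right carbon count in one step.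

**Alternative 2:** The bonds from C-a to the arm CH2 and from C-b to the acyl carbon are cut. Irradiation near 300 nm of 2-tert-butyl-6-methyl-1,3-dioxin-4-one A8 (one enantiomer, that leading to the 1R,2R series) with the same alkene that opens the chosen route (compound 1) would give the cyclobutane photoadduct A9 (de Mayo reaction). Acetal cleavage and retro-aldol opening would release keto acid A10.

- Merits: it is the shortest road. A10 carries the finished acetyl group on C-b, so no Wacker oxidation is needed, and a CH2CO2H arm on C-a.
- Weak points: the configuration at C-a and C-b is the product of two selectivities. One is the face of the dioxinone that is attacked. The other is whether the cyclopentane ends syn or anti to the dioxinone ring, and the two orientations give opposite enantiomers of A10 after ring opening. A tetrasubstituted alkene is a demanding partner. The chirality comes from a stoichiometric reagent. The acid must be brought to the aldehyde level beside a ketone.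
- Comparison: in step economy this road is better than the chosen plan. The chosen plan sets against it a single enantiodetermining event under catalyst control on a meso substrate, access to either enantiomer by choice of ligand, and independence from syn/anti ratios in a photoreaction.

**Alternative 3:** The bond from C-b to its ring CH2 neighbour and the bond from the arm carbonyl carbon to the future acyl carbon are cut. Acetone-sensitised irradiation of enantiopure 4,5-dimethylbicyclo[2.2.2]oct-5-en-2-one A11 would cause a 1,2-acyl shift with cyclopropane closure (oxa-di-π-methane rearrangement) to tricyclic ketone A12. Dissolving-metal opening of the cyclopropane gives a regiodefined enolate that can be silylated to A6 and ozonised to A7.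

- Merits: the rearrangement is stereospecific, and the enolate is formed on the correct side without a chiral base.
- Weak points: all chirality must be present in A11, which needs a regiocontrolled Diels–Alder route and a resolution or an asymmetric cycloaddition. The sequence to A7 is the longest of the four. It ends at the same formyl acid as Alternative 1, with the same missing enone carbon.
- Comparison: in fidelity of stereochemical transfer it is at least as good as the chosen plan. The chosen plan is several steps shorter and creates the chirality by catalysis from an achiral hydrocarbon.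

Key step: step 4

**Remarks on the chemistry (assumptions):**
- The sense of induction of the molybdenum catalyst on the new meso alkene 5 cannot be derived with certainty. One calibration run settles the choice of aryloxide enantiomer, and nothing else in the route depends on it.
- Photoadduct 3 is drawn as the anti isomer. The syn isomer converges on the same alkene 5.
- In the catalyst, Ad is 1-adamantyl and Ar*OH is 3,3'-dibromo-2'-(tert-butyldimethylsilyloxy)-5,5',6,6',7,7',8,8'-octahydro-1,1'-binaphthalen-2-ol.

## Route

Step 1
Reactants: 1 1,2-dimethylcyclopentene; 2 maleic anhydride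
Product: 3 cis-1,5-dimethylbicyclo[3.2.0]heptane-6,7-dicarboxylic anhydride (meso, ring fusion cis, anhydride ring anti to the three-carbon bridge)
Conditions: hν (medium-pressure Hg lamp, Pyrex), PhCOMe (0.1 equiv), EtOAc, 20 °C
Reagents that add atoms: none
Why: Triplet-sensitised [2+2] photocycloaddition of maleic anhydride to an alkene; the bicyclo[3.2.0] fusion and the anhydride ring can only be cis, so the adduct keeps a mirror plane, and the syn or anti relation of the outer rings is erased in step 3.

Step 2
Reactants: 3 anhydride
Product: 4 cis-1,5-dimethylbicyclo[3.2.0]heptane-6,7-cis-dicarboxylic acid (meso)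
Conditions: H2O, acetone, 55 °C
Reagents that add atoms: water, O
Why: Hydrolysis of a strained cyclic anhydride; no stereocentre is touched.

Step 3
Reactants: 4 diacid
Product: 5 cis-1,5-dimethylbicyclo[3.2.0]hept-6-ene (meso)
Conditions: Pb(OAc)4, pyridine, 65 °C
Reagents that add atoms: none
Why: Oxidative bis-decarboxylation of a vicinal cis-diacid by tetravalent lead is the classical passage from maleic anhydride photoadducts to cyclobutenes; the mirror plane is kept, so 5 is meso.

Step 4
Reactants: 5 meso cyclobutene; 6 butyl vinyl ether
Product: 7 (1R,2S)-1-[(Z)-2-butoxyethenyl]-2-ethenyl-1,2-dimethylcyclopentane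
Conditions: Mo(NAd)(CHCMe2Ph)(2,5-Me2NC4H2)(OAr*) (5 mol %, hexavalent molybdenum, formed in situ from Mo(NAd)(CHCMe2Ph)(2,5-Me2NC4H2)2 and the enantiomer of Ar*OH that leads to (1R,2S)-7), 6 (10 equiv), C6H6, 22 °C
Reagents that add atoms: none
Why: Ring-opening cross-metathesis by the Chauvin cycle: the alkylidene Mo=CH(OBu) formed from 6 adds across the strained alkene of 5 to a metallacyclobutane, cycloreversion opens the four-membered ring and leaves CH=CH(OBu) on one former alkene carbon and a molybdenum alkylidene on the other, and a second molecule of 6 releases this as the vinyl group and returns Mo=CH(OBu). The closest known reaction type is the enantioselective, Z-selective ring-opening cross-metathesis of meso cyclobutenes and oxabicyclic alkenes with enol ethers under stereogenic-at-molybdenum monoaryloxide pyrrolide complexes, from which 5 differs by its two flanking quaternary carbons. No ring is closed; the cyclobutene is opened and the cyclopentane passes through unchanged. The molecule becomes chiral only because the mirror plane is lost, and both quaternary centres are fixed in the one event in which the stereogenic molybdenum centre with its enantiopure aryloxide selects one of the two enantiotopic alkene carbons for bonding to the alkoxy-substituted alkylidene carbon (catalyst control). Their cis relation is inherited from the ring fusion of 5. The step needs enantiotopic-group selection and cross-metathesis in preference to ring-opening oligomerisation; the second is secured by the excess of the enol ether, by the release of cyclobutene strain that makes the opening irreversible, and by the quaternary carbons that shield the product alkenes from further metathesis. The catalyst is expected to approach the face that carries the two methyl groups, since the other face lies under the three-carbon bridge. The enol ether geometry is lost in step 5 and does not matter.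

Step 5
Reactants: 7 enol ether
Product: 8 (1R,2S)-1-(2,2-dimethoxyethyl)-2-ethenyl-1,2-dimethylcyclopentane
Conditions: PPTS (0.1 equiv), MeOH, 40 °C
Reagents that add atoms: methanol, CO
Why: Acid-catalysed addition of methanol to the enol ether and acetal exchange through oxocarbenium ions give the dimethyl acetal; the weak acid does not protonate the vinyl group, and solvent methanol captures the oxocarbenium ion before the neighbouring vinyl group can (Prins closure).

Step 6
Reactants: 8 vinyl acetal
Product: 9 1-[(1R,2R)-2-(2,2-dimethoxyethyl)-1,2-dimethylcyclopentyl]ethan-1-one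
Conditions: PdCl2 (0.2 equiv), CuCl (1 equiv), O2 (1 atm), DMF/H2O 7:1, 25 °C
Reagents that add atoms: water, O
Why: Tsuji–Wacker oxidation: Markovnikov hydroxypalladation of the monosubstituted alkene by divalent palladium and β-hydride elimination give the methyl ketone; a vinyl group on a quaternary carbon reacts slowly but with the normal regiochemistry, and the acetal is expected to survive the aqueous DMF medium.

Step 7
Reactants: 10 methyl 2-hydroxy-2-methylpropanoate
Product: 11 methyl 2-methyl-2-(triethylsilyloxy)propanoate
Conditions: Et3SiOTf, 2,6-lutidine, CH2Cl2, 0 °C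
Reagents that add atoms: triethylsilyl trifluoromethanesulfonate, CC[Si](CC)(CC)OS(=O)(=O)C(F)(F)F
Why: Silylation of a hindered tertiary alcohol with a silyl triflate and a hindered pyridine base.

Step 8
Reactants: 11 silyloxy ester
Product: 12 2-methyl-2-(triethylsilyloxy)propanal
Conditions: iBu2AlH (1.1 equiv), CH2Cl2, −78 °C; aq. potassium sodium tartrate (KNaC4H4O6)
Reagents that add atoms: none
Why: Partial reduction of an α-oxygenated ester; the chelated aluminium hemiacetal persists at −78 °C, so the aldehyde is set free only on work-up.

Step 9
Reactants: 9 methyl ketone; 12 aldehyde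
Product: 13 1-[(1R,2R)-2-(2,2-dimethoxyethyl)-1,2-dimethylcyclopentyl]-3-hydroxy-4-methyl-4-(triethylsilyloxy)pentan-1-one (both epimers at C-3)
Conditions: LiN(iPr)2 (1.1 equiv), THF, −78 °C; then 12 (1.2 equiv), −78 °C; aq. NH4Cl
Reagents that add atoms: none
Why: Crossed aldol addition of a lithium enolate; 9 can enolise only at its methyl group because the other α-carbon is quaternary, and 12 has no α-hydrogen, so one constitution results and the new carbinol centre is removed in step 10.

Step 10
Reactants: 13 aldol adduct
Product: 15 (E)-1-[(1R,2R)-2-(2,2-dimethoxyethyl)-1,2-dimethylcyclopentyl]-4-methyl-4-(triethylsilyloxy)pent-2-en-1-one, via secondary mesylate 14 (not isolated)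
Conditions: MsCl, Et3N, CH2Cl2, 0 °C; then DBU, rt
Reagents that add atoms: none
Why: Mesylation and E1cB elimination of the β-sulfonyloxy ketone complete the aldol condensation; the E enone is favoured because the bulky silyloxy-bearing carbon avoids the acyl group.

Step 11
Reactants: 15 enone acetal
Product: 16 2-[(1R,2R)-1,2-dimethyl-2-[(E)-4-methyl-4-(triethylsilyloxy)pent-2-enoyl]cyclopentyl]acetaldehyde
Conditions: PPTS, acetone/H2O 9:1, 45 °C
Reagents that add atoms: water, O
Why: Acid-catalysed acetal hydrolysis; the hindered tertiary silyl ether tolerates the weak acid, and the enone has no enolisable α'- or γ-hydrogen through which the new aldehyde could cyclise onto it.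

Step 12
Reactants: 17 2-methylbenzene-1,4-diol
Product: 18 2-methyl-4-[tri(propan-2-yl)silyloxy]phenol
Conditions: iPr3SiCl (1.0 equiv), imidazole, DMF, 0 °C
Reagents that add atoms: chlorotri(propan-2-yl)silane, CC(C)[Si](Cl)(C(C)C)C(C)C
Why: Silylation with a bulky chlorosilane distinguishes the two phenols by hindrance; the hydroxyl without an ortho substituent reacts first and the second silylation next to the methyl group is slow.

Step 13
Reactants: 18 monosilyl ether
Product: 19 [3-methyl-4-(prop-2-enyloxy)phenoxy]tri(propan-2-yl)silane
Conditions: allyl bromide, K2CO3, acetone, reflux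
Reagents that add atoms: 3-bromoprop-1-ene, C=CCBr
Why: Williamson etherification of the remaining phenol; the aryl silyl ether is stable to carbonate in dry acetone.

Step 14
Reactants: 19 allyl aryl ether
Product: 20 2-methyl-6-(prop-2-enyl)-4-[tri(propan-2-yl)silyloxy]phenol
Conditions: PhNEt2, 190 °C
Reagents that add atoms: none
Why: Aromatic Claisen rearrangement ([3,3]-sigmatropic shift, then tautomerisation); only one ortho position is free, while migration to the methyl-bearing ortho carbon is reversible and the para position is blocked by oxygen.

Step 15
Reactants: 20 phenol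
Product: 21 [4-methoxy-3-methyl-5-(prop-2-enyl)phenoxy]tri(propan-2-yl)silane
Conditions: MeI, K2CO3, acetone, reflux
Reagents that add atoms: iodomethane, CI
Why: O-Methylation of a 2,6-disubstituted phenol by SN2 reaction of its phenoxide with the smallest electrophile.

Step 16
Reactants: 21 allylarene; 22 2-methylprop-2-enal
Product: 23 (E)-4-[2-methoxy-3-methyl-5-[tri(propan-2-yl)silyloxy]phenyl]-2-methylbut-2-enal
Conditions: RuCl2(H2IMes)(=CH-C6H4-2-OiPr) (second-generation Hoveyda–Grubbs catalyst, 5 mol %), 22 (5 equiv), CH2Cl2, 40 °C
Reagents that add atoms: none
Why: Olefin cross-metathesis of a terminal alkene with methacrolein; the conjugated trisubstituted enal forms under thermodynamic control as the E isomer, and loss of ethene drives the reaction.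

Step 17
Reactants: 23 enal
Product: 24 (E)-4-[2-methoxy-3-methyl-5-[tri(propan-2-yl)silyloxy]phenyl]-2-methylbut-2-en-1-ol
Conditions: NaBH4, CeCl3·7H2O, MeOH, 0 °C
Reagents that add atoms: none
Why: Luche reduction gives clean 1,2-reduction of the enal without touching the alkene.

Step 18
Reactants: 24 allylic alcohol
Product: 26 [3-[(E)-4-(benzenesulfonyl)-3-methylbut-2-enyl]-4-methoxy-5-methylphenoxy]tri(propan-2-yl)silane, via allylic bromide 25 (not isolated)
Conditions: CBr4, PPh3, CH2Cl2, 0 °C; then PhSO2Na, DMF, rt
Reagents that add atoms: sodium benzenesulfinate, [Na+].[O-]S(=O)c1ccccc1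
Why: Appel bromination under neutral conditions, then SN2 S-alkylation of the sulfinate at the primary allylic carbon; neither step disturbs the alkene geometry.

Step 19
Reactants: 26 allylic sulfone; 16 aldehyde
Product: 27 β-hydroxy sulfone, (E)-1-[(1R,2R)-2-[(E)-3-(benzenesulfonyl)-2-hydroxy-6-[2-methoxy-3-methyl-5-[tri(propan-2-yl)silyloxy]phenyl]-4-methylhex-4-enyl]-1,2-dimethylcyclopentyl]-4-methyl-4-(triethylsilyloxy)pent-2-en-1-one (mixture of diastereomers at C-2 and C-3 of the hexenyl chain)
Conditions: 26 (1.2 equiv), nBuLi (1.15 equiv), THF, −78 °C; then 16, −78 °C; AcOH, −78 °C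
Reagents that add atoms: none
Why: Addition of a lithiated allylic sulfone through its α-carbon to an aldehyde, with the E alkene of the sulfone retained at low temperature; the unhindered aldehyde is far more electrophilic than the enone, whose carbonyl sits on a quaternary carbon and whose β-carbon is neopentyl-like. The cold acidic quench prevents retro-addition, and both new centres are destroyed in steps 20 and 21.

Step 20
Reactants: 27 β-hydroxy sulfone
Product: 28 β-keto sulfone, (E)-1-[(1R,2R)-2-[(E)-3-(benzenesulfonyl)-6-[2-methoxy-3-methyl-5-[tri(propan-2-yl)silyloxy]phenyl]-4-methyl-2-oxohex-4-enyl]-1,2-dimethylcyclopentyl]-4-methyl-4-(triethylsilyloxy)pent-2-en-1-one (both epimers at C-3 of the hexenyl chain)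
Conditions: Dess–Martin periodinane, CH2Cl2, 0 °C to rt
Reagents that add atoms: none
Why: Dess–Martin oxidation of a secondary alcohol under non-basic conditions; the alkenes, silyl ethers and electron-rich arene are inert to the periodinane.

Step 21
Reactants: 28 β-keto sulfone
Product: 29 (E)-1-[(1R,2R)-2-[(E)-6-[2-methoxy-3-methyl-5-[tri(propan-2-yl)silyloxy]phenyl]-4-methyl-2-oxohex-4-enyl]-1,2-dimethylcyclopentyl]-4-methyl-4-(triethylsilyloxy)pent-2-en-1-one
Conditions: SmI2 (2.2 equiv), THF/MeOH 10:1, −78 °C
Reagents that add atoms: none
Why: Reductive desulfonylation of an α-sulfonyl ketone by divalent samarium: two single-electron transfers expel benzenesulfinate, and the samarium enolate is protonated by methanol at its α-carbon, which leaves the alkene β,γ and E. α-Sulfonyl ketones take up electrons from SmI2 at −78 °C much faster than an enone does in the absence of HMPA, and the proton source quenches the enolate before it can add to the enone carbonyl.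

Step 22
Reactants: 29 bis-silyl ether
Product: 30 (E)-1-[(1R,2R)-2-[(E)-6-(5-hydroxy-2-methoxy-3-methylphenyl)-4-methyl-2-oxohex-4-enyl]-1,2-dimethylcyclopentyl]-4-hydroxy-4-methylpent-2-en-1-one (CNP0305066.1)
Conditions: Bu4NF, AcOH (1:1), THF, 0 °C to rt
Reagents that add atoms: none
Why: Fluoride-induced cleavage of the aryl and the tertiary alkyl silyl ether; acetic acid protonates the phenoxide and alkoxide as they form, so the β,γ-unsaturated ketone is neither isomerised nor cyclised onto the enone.

## Compound list

1 | 1,2-dimethylcyclopentene | CC1=C(C)CCC1 | starting material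
2 | maleic anhydride | O=C1OC(=O)C=C1 | starting material
3 | cis-1,5-dimethylbicyclo[3.2.0]heptane-6,7-dicarboxylic anhydride (meso, anti isomer drawn) | C[C@]12CCC[C@@]1(C)[C@@H]3C(=O)OC(=O)[C@H]23 | intermediate
4 | cis-1,5-dimethylbicyclo[3.2.0]heptane-6,7-cis-dicarboxylic acid (meso) | C[C@]12CCC[C@@]1(C)[C@H](C(=O)O)[C@@H]2C(=O)O | intermediate
5 | cis-1,5-dimethylbicyclo[3.2.0]hept-6-ene (meso) | C[C@]12CCC[C@@]1(C)C=C2 | intermediate
6 | butyl vinyl ether | C=COCCCC | starting material
7 | (1R,2S)-1-[(Z)-2-butoxyethenyl]-2-ethenyl-1,2-dimethylcyclopentane | CCCCO/C=C\[C@@]1(C)CCC[C@@]1(C)C=C | intermediate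
8 | (1R,2S)-1-(2,2-dimethoxyethyl)-2-ethenyl-1,2-dimethylcyclopentane | COC(OC)C[C@@]1(C)CCC[C@@]1(C)C=C | intermediate
9 | 1-[(1R,2R)-2-(2,2-dimethoxyethyl)-1,2-dimethylcyclopentyl]ethan-1-one | COC(OC)C[C@@]1(C)CCC[C@@]1(C)C(C)=O | intermediate
10 | methyl 2-hydroxy-2-methylpropanoate | COC(=O)C(C)(C)O | starting material
11 | methyl 2-methyl-2-(triethylsilyloxy)propanoate | COC(=O)C(C)(C)O[Si](CC)(CC)CC | intermediate
12 | 2-methyl-2-(triethylsilyloxy)propanal | O=CC(C)(C)O[Si](CC)(CC)CC | intermediate
13 | aldol adduct, 3-hydroxy ketone (both C-3 epimers) | COC(OC)C[C@@]1(C)CCC[C@@]1(C)C(=O)CC(O)C(C)(C)O[Si](CC)(CC)CC | intermediate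
14 | methanesulfonate of 13 (not isolated) | COC(OC)C[C@@]1(C)CCC[C@@]1(C)C(=O)CC(OS(C)(=O)=O)C(C)(C)O[Si](CC)(CC)CC | intermediate
15 | (E)-enone dimethyl acetal | COC(OC)C[C@@]1(C)CCC[C@@]1(C)C(=O)/C=C/C(C)(C)O[Si](CC)(CC)CC | intermediate
16 | (E)-enone aldehyde | O=CC[C@@]1(C)CCC[C@@]1(C)C(=O)/C=C/C(C)(C)O[Si](CC)(CC)CC | intermediate
17 | 2-methylbenzene-1,4-diol | Cc1cc(O)ccc1O | starting material
18 | 2-methyl-4-[tri(propan-2-yl)silyloxy]phenol | Cc1cc(O[Si](C(C)C)(C(C)C)C(C)C)ccc1O | intermediate
19 | [3-methyl-4-(prop-2-enyloxy)phenoxy]tri(propan-2-yl)silane | C=CCOc1ccc(O[Si](C(C)C)(C(C)C)C(C)C)cc1C | intermediate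
20 | 2-methyl-6-(prop-2-enyl)-4-[tri(propan-2-yl)silyloxy]phenol | C=CCc1cc(O[Si](C(C)C)(C(C)C)C(C)C)cc(C)c1O | intermediate
21 | [4-methoxy-3-methyl-5-(prop-2-enyl)phenoxy]tri(propan-2-yl)silane | C=CCc1cc(O[Si](C(C)C)(C(C)C)C(C)C)cc(C)c1OC | intermediate
22 | 2-methylprop-2-enal | CC(=C)C=O | starting material
23 | (E)-4-aryl-2-methylbut-2-enal (aryl = 2-methoxy-3-methyl-5-triisopropylsilyloxyphenyl) | COc1c(C)cc(O[Si](C(C)C)(C(C)C)C(C)C)cc1C/C=C(\C)C=O | intermediate
24 | (E)-4-aryl-2-methylbut-2-en-1-ol | COc1c(C)cc(O[Si](C(C)C)(C(C)C)C(C)C)cc1C/C=C(\C)CO | intermediate
25 | (E)-allylic bromide (not isolated) | COc1c(C)cc(O[Si](C(C)C)(C(C)C)C(C)C)cc1C/C=C(\C)CBr | intermediate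
26 | (E)-allylic phenyl sulfone | COc1c(C)cc(O[Si](C(C)C)(C(C)C)C(C)C)cc1C/C=C(\C)CS(=O)(=O)c1ccccc1 | intermediate
27 | β-hydroxy sulfone (diastereomers at the carbinol and sulfonyl carbons) | COc1c(C)cc(O[Si](C(C)C)(C(C)C)C(C)C)cc1C/C=C(\C)C(C(O)C[C@@]1(C)CCC[C@@]1(C)C(=O)/C=C/C(C)(C)O[Si](CC)(CC)CC)S(=O)(=O)c1ccccc1 | intermediate
28 | β-keto sulfone (epimers at the sulfonyl carbon) | COc1c(C)cc(O[Si](C(C)C)(C(C)C)C(C)C)cc1C/C=C(\C)C(C(=O)C[C@@]1(C)CCC[C@@]1(C)C(=O)/C=C/C(C)(C)O[Si](CC)(CC)CC)S(=O)(=O)c1ccccc1 | intermediate
29 | bis-silyl ether of the target | COc1c(C)cc(O[Si](C(C)C)(C(C)C)C(C)C)cc1C/C=C(\C)CC(=O)C[C@@]1(C)CCC[C@@]1(C)C(=O)/C=C/C(C)(C)O[Si](CC)(CC)CC | intermediate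
30 | (E)-1-[(1R,2R)-2-[(E)-6-(5-hydroxy-2-methoxy-3-methylphenyl)-4-methyl-2-oxohex-4-enyl]-1,2-dimethylcyclopentyl]-4-hydroxy-4-methylpent-2-en-1-one | COc1c(C)cc(O)cc1C/C=C(\C)CC(=O)C[C@@]1(C)CCC[C@@]1(C)C(=O)/C=C/C(C)(C)O | target

## Step count and least certain steps

Total: 22 steps. Longest linear sequence: 13 steps (1, 2, 3, 4, 5, 6, 9, 10, 11, 19, 20, 21, 22). The arene branch has 7 steps (12 to 18) and the aldehyde branch 2 steps (7, 8).

**Step 4 (key step).** Both faces of the cyclobutene are hindered, one by two methyl groups and one by the three-carbon bridge. The catalyst may therefore decay before the alkylidene engages the alkene, or the two enantiotopic alkene carbons may be poorly distinguished at a substrate bulkier than those on which this catalyst class has been used. Ring-opening oligomerisation would compete if cross-metathesis with the enol ether were slow.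

The fallback gives up metathesis for oxidative opening and enzymatic desymmetrisation. It sets out from 5 and returns at 8.
- Ozonolysis of 5 with NaBH4 work-up should give the meso diol cis-(1,2-dimethylcyclopentane-1,2-diyl)dimethanol F1.
- A lipase with vinyl acetate should acylate one enantiotopic hydroxymethyl group to the monoacetate F2.
- Dess–Martin oxidation gives the acetoxy aldehyde F3, and Wittig methylenation (Ph3P=CH2) the vinyl acetate F4.
- Methanolysis with K2CO3 gives the alcohol F5, and a second oxidation the aldehyde F6.
- Ph3P=CHOMe gives the methyl enol ether F7, which PPTS in methanol converts into 8.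
- If the lipase acylates the other hydroxymethyl group, the two Wittig reactions are exchanged.

**Step 3.** The lead tetraacetate bis-decarboxylation may stop at low conversion. The strained alkene may be oxidised further at its allylic positions. The volatile hydrocarbon may be lost on isolation.

The fallback reaches 5 without photochemistry or lead. It sets out from 1 and returns at 5.
- Dichloroketene, made from Cl3CCOCl and Zn(Cu), should add to 1 to give 7,7-dichloro-1,5-dimethylbicyclo[3.2.0]heptan-6-one F8.
- Zn in AcOH removes the chlorine atoms to give the cyclobutanone F9.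
- TsNHNH2 gives the tosylhydrazone F10.
- MeLi (Shapiro reaction) gives 5. The only α-hydrogens lie on the CH2 group, so the alkene can form in one position only.

**Step 6.** Hydroxypalladation of a vinyl group on a quaternary carbon is slow. During a long reaction the acid formed from PdCl2 and CuCl may cleave the acetal, and the keto aldehyde so released would close by intramolecular aldol reaction. Some oxidation at the terminal carbon is also possible.

The fallback replaces the palladium chemistry by radical hydration. It sets out from 8 and returns at 9.
- Co(acac)2 (divalent cobalt), PhSiH3 and O2 in iPrOH (Mukaiyama hydration) should give the Markovnikov alcohol 1-[(1R,2R)-2-(2,2-dimethoxyethyl)-1,2-dimethylcyclopentyl]ethan-1-ol F11 under neutral conditions.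
- Dess–Martin oxidation gives 9.

**Step 21.** Electron transfer to the enone may compete with that to the α-sulfonyl ketone, leading to saturation or reductive loss of the γ-silyloxy group. The samarium enolate may also close onto the enone carbonyl through a six-membered ring before it is protonated.

The fallback avoids the sulfone and with it every reductive step; it also removes the sulfone addition of step 19 from the route. It sets out from 24 (with 16) and returns at 29.
- Alcohol 24 is converted with MsCl, LiCl and 2,4,6-collidine into the (E)-allylic chloride F12.
- Activated barium, from BaI2 and lithium biphenylide, turns F12 at −78 °C into an allylbarium reagent. Such reagents add to aldehydes through their α-carbon with retention of alkene geometry.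
- Addition to 16 should give the homoallylic alcohol F13.
- Dess–Martin oxidation gives 29.

## Further compounds

F1 | step 4 | cis-(1,2-dimethylcyclopentane-1,2-diyl)dimethanol (meso) | OC[C@@]1(C)CCC[C@@]1(C)CO
F2 | step 4 | monoacetate of F1 (acetate on the C-a hydroxymethyl group) | CC(=O)OC[C@@]1(C)CCC[C@@]1(C)CO
F3 | step 4 | acetoxy aldehyde | CC(=O)OC[C@@]1(C)CCC[C@@]1(C)C=O
F4 | step 4 | vinyl acetate | CC(=O)OC[C@@]1(C)CCC[C@@]1(C)C=C
F5 | step 4 | vinyl alcohol | OC[C@@]1(C)CCC[C@@]1(C)C=C
F6 | step 4 | vinyl aldehyde | O=C[C@@]1(C)CCC[C@@]1(C)C=C
F7 | step 4 | methyl enol ether (E/Z mixture) | COC=C[C@@]1(C)CCC[C@@]1(C)C=C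
F8 | step 3 | 7,7-dichloro-1,5-dimethylbicyclo[3.2.0]heptan-6-one (racemic, cis-fused) | C[C@]12CCC[C@@]1(C)C(Cl)(Cl)C2=O
F9 | step 3 | 1,5-dimethylbicyclo[3.2.0]heptan-6-one (racemic, cis-fused) | C[C@]12CCC[C@@]1(C)CC2=O
F10 | step 3 | 4-methylbenzenesulfonylhydrazone of F9 | C[C@]12CCC[C@@]1(C)CC2=NNS(=O)(=O)c1ccc(C)cc1
F11 | step 6 | 1-[(1R,2R)-2-(2,2-dimethoxyethyl)-1,2-dimethylcyclopentyl]ethan-1-ol (both carbinol epimers) | COC(OC)C[C@@]1(C)CCC[C@@]1(C)C(C)O
F12 | step 21 | (E)-allylic chloride corresponding to 24 | COc1c(C)cc(O[Si](C(C)C)(C(C)C)C(C)C)cc1C/C=C(\C)CCl
F13 | step 21 | homoallylic alcohol (both carbinol epimers) | COc1c(C)cc(O[Si](C(C)C)(C(C)C)C(C)C)cc1C/C=C(\C)CC(O)C[C@@]1(C)CCC[C@@]1(C)C(=O)/C=C/C(C)(C)O[Si](CC)(CC)CC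
A1 | alternative 1 | butane-2,3-dione | CC(=O)C(C)=O
A2 | alternative 1 | dimethyl 3-oxopentanedioate | COC(=O)CC(=O)CC(=O)OC
A3 | alternative 1 | tetramethyl cis-1,5-dimethyl-3,7-dioxobicyclo[3.3.0]octane-2,4,6,8-tetracarboxylate | COC(=O)C1C(=O)C(C(=O)OC)[C@]2(C)C(C(=O)OC)C(=O)C(C(=O)OC)[C@]12C
A4 | alternative 1 | cis-1,5-dimethylbicyclo[3.3.0]octane-3,7-dione | C[C@]12CC(=O)C[C@@]1(C)CC(=O)C2
A5 | alternative 1 | cis-1,5-dimethylbicyclo[3.3.0]octan-3-one (meso) | C[C@]12CCC[C@@]1(C)CC(=O)C2
A6 | alternative 1 | trimethylsilyl enol ether of A5 (single enantiomer) | C[Si](C)(C)OC1=C[C@]2(C)CCC[C@]2(C)C1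
A7 | alternative 1 | 2-[(1R,2R)-2-formyl-1,2-dimethylcyclopentyl]acetic acid | OC(=O)C[C@@]1(C)CCC[C@@]1(C)C=O
A8 | alternative 2 | 2-tert-butyl-6-methyl-1,3-dioxin-4-one (single enantiomer; the acetal carbon is written without a stereodescriptor here and in A9) | CC1=CC(=O)OC(C(C)(C)C)O1
A9 | alternative 2 | cis-anti-cis photoadduct (tricyclic acetal lactone) | CC(C)(C)C1OC(=O)[C@H]2[C@@](C)(O1)[C@]3(C)CCC[C@]23C
A10 | alternative 2 | 2-[(1R,2R)-2-acetyl-1,2-dimethylcyclopentyl]acetic acid | OC(=O)C[C@@]1(C)CCC[C@@]1(C)C(C)=O
A11 | alternative 3 | 4,5-dimethylbicyclo[2.2.2]oct-5-en-2-one (single enantiomer) | O=C1C[C@@]2(C)CC[C@@H]1C=C2C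
A12 | alternative 3 | 1,5-dimethyltricyclo[3.3.0.0(2,8)]octan-3-one | O=C1C[C@@]2(C)CC[C@H]3[C@@H]1[C@@]23C
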